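**Plan**

- Retrosynthesis: after ester hydrolysis, the bond between the carbinol carbon and the 1,1-disubstituted alkene carbon is cut, giving an oxane aldehyde and the enol triflate of (E)-geranylacetone. The enabling feature is the allylic alcohol unit CH(OH)–C(=CH2)–CH2: its alkene carbon is the ketone carbon of geranylacetone and its carbinol carbon is an aldehyde carbon, so two electrophilic carbonyl-derived carbons can be joined by nickel/chromium polarity reversal. The oxane ring carries only an ether and an acrylate ester, which an alkenylchromium reagent leaves alone.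
- In the aldehyde half, the acrylate =CH2 is cut first (Mannich methylenation), then the C2–H and C2–CH2CO2Me bonds of the oxane ring (lactone plus acetate enolate, silane reduction), then the C5–CH2CH2CO bond (Michael addition of an acyl oxazolidinone to tert-butyl acrylate).
- Forward: the C5 branch point is built first, the six-membered lactone is closed, the lactone becomes the 2,5-trans oxane, the butenyl arm becomes the masked aldehyde, the acrylate is completed, the aldehyde is freed, the geranylacetone-derived chain is coupled, and the ester is hydrolysed.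
- Stereochemistry: ring C5 from the (R)-4-benzyloxazolidinone auxiliary; ring C2 from axial hydride delivery to the ring oxocarbenium ion; the carbinol from the chiral chromium catalyst; the (E)-trisubstituted alkene is bought with geranylacetone.

Key step: step 9

Assumption: (E)-geranylacetone is used as the single geometric isomer, the acid is carried as its methyl ester until the last step, and the ligand antipode in step 9 is the one that gives Si-face addition to the aldehyde (to be confirmed on the first coupling by Mosher ester analysis).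

**Route**

Step 1
Reactants: 1 (R)-4-benzyloxazolidin-2-one; 2 hex-5-enoyl chloride
Product: 3 (R)-4-benzyl-3-(hex-5-enoyl)oxazolidin-2-one
Conditions: n-BuLi, THF, −78 °C; then 2, −78 → 0 °C
Reagents that add atoms: none
Why: N-acylation of the lithiated oxazolidinone by the acid chloride (standard auxiliary loading) should proceed cleanly and creates no new stereocenter.

Step 2
Reactants: 3 (R)-4-benzyl-3-(hex-5-enoyl)oxazolidin-2-one; 4 tert-butyl acrylate
Product: 5 tert-butyl (4S)-4-{[(4R)-4-benzyl-2-oxo-1,3-oxazolidin-3-yl]carbonyl}oct-7-enoate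
Conditions: TiCl4/Ti(OiPr)4 (3:1), i-Pr2NEt, CH2Cl2, 0 °C; then 4, 0 °C → rt
Reagents that add atoms: none
Why: Auxiliary-controlled (Evans-type) titanium-enolate Michael addition, in which the chelated Z-enolate should add to the acrylate from the face opposite the benzyl group of the (R)-auxiliary and so set the future ring C5 as (S).

Step 3
Reactants: 5 tert-butyl (4S)-4-{[(4R)-4-benzyl-2-oxo-1,3-oxazolidin-3-yl]carbonyl}oct-7-enoate
Product: 7 (5S)-5-(but-3-en-1-yl)oxan-2-one, via hydroxy ester 6 (not isolated)
Conditions: LiBH4, MeOH (1 equiv), THF, 0 °C; aqueous work-up; then crude with p-TsOH·H2O (cat.), toluene, 80 °C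
Reagents that add atoms: none
Why: Reductive removal of the auxiliary (the imide should be reduced faster than the tert-butyl ester) followed by acid-catalysed lactonisation of the δ-hydroxy tert-butyl ester with loss of isobutene, with the stereocenter untouched.

Step 4
Reactants: 7 (5S)-5-(but-3-en-1-yl)oxan-2-one; 8 methyl acetate
Product: 10 methyl 2-[(2R,5S)-5-(but-3-en-1-yl)oxan-2-yl]acetate, via hemiketal 9 (not isolated)
Conditions: LiN(iPr)2, 8, THF, −78 °C; then 7, −78 °C, AcOH quench; crude with Et3SiH, CF3CO2H, CH2Cl2, −20 → 0 °C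
Reagents that add atoms: none
Why: Claisen-type addition of the ester enolate to the lactone followed by ionic hydrogenation (silane/acid reduction of the hemiketal), in which hydride should enter axially at C2 of the oxocarbenium half-chair that holds the C5 chain pseudo-equatorial, giving the 2,5-trans (diequatorial) ring and setting C2 as (R).

Step 5
Reactants: 10 methyl 2-[(2R,5S)-5-(but-3-en-1-yl)oxan-2-yl]acetate
Product: 12 methyl 2-[(2R,5R)-5-(3,3-dimethoxypropyl)oxan-2-yl]acetate, via aldehyde 11 (not isolated)
Conditions: O3, CH2Cl2/MeOH, −78 °C; Me2S, −78 °C → rt; then HC(OMe)3, p-TsOH·H2O (cat.), MeOH, rt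
Reagents that add atoms: trimethyl orthoformate COC(OC)OC (the two methoxy groups of the acetal); ozone [O-][O+]=O (oxygen of intermediate 11 only)
Why: Ozonolysis of the only alkene with reductive work-up and acid-catalysed acetalisation should mask the aldehyde for the enolate chemistry of step 6 without touching a stereocenter (the change of the C5 descriptor is a priority change only).

Step 6
Reactants: 12 methyl 2-[(2R,5R)-5-(3,3-dimethoxypropyl)oxan-2-yl]acetate
Product: 15 methyl 2-[(2R,5R)-5-(3,3-dimethoxypropyl)oxan-2-yl]prop-2-enoate, via Mannich base 13 (not isolated), via ammonium iodide 14 (not isolated)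
Conditions: LiN(iPr)2, THF, −78 °C; CH2=NMe2+ I−, −78 °C → rt; then MeI, MeOH, rt; then DBU, CH2Cl2, rt
Reagents that add atoms: Eschenmoser's salt (N,N-dimethylmethyleneiminium iodide) C=[N+](C)C.[I-] (the methylene carbon); iodomethane CI (methyl group of intermediate 14 only)
Why: Ester-enolate Mannich reaction with Eschenmoser's salt, quaternisation and E1cB loss of trimethylamine (α-methylenation of an ester) should give the acrylate, and a transient opening of the ring by β-elimination would only re-close to the same diequatorial ring.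

Step 7
Reactants: 15 methyl 2-[(2R,5R)-5-(3,3-dimethoxypropyl)oxan-2-yl]prop-2-enoate
Product: 16 methyl 2-[(2R,5R)-5-(3-oxopropyl)oxan-2-yl]prop-2-enoate
Conditions: 1 M HCl, THF, rt
Reagents that add atoms: water O
Why: Acid-catalysed hydrolysis of the dimethyl acetal should free the aldehyde, while the acrylate ester and the cyclic ether are stable to dilute acid at room temperature.

Step 8
Reactants: 17 (E)-geranylacetone
Product: 18 (5E)-6,10-dimethylundeca-1,5,9-trien-2-yl trifluoromethanesulfonate
Conditions: KN(SiMe3)2, THF, −78 °C; then PhNTf2, −78 → 0 °C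
Reagents that add atoms: N-phenylbis(trifluoromethanesulfonimide) O=S(=O)(N(c1ccccc1)S(=O)(=O)C(F)(F)F)C(F)(F)F
Why: Kinetic deprotonation of the methyl ketone at the methyl group and O-sulfonylation of the enolate (enol triflate formation) should place the 1,1-disubstituted alkene and its activating group in one operation, leaving the (E)-alkene untouched.

Step 9
Reactants: 16 methyl 2-[(2R,5R)-5-(3-oxopropyl)oxan-2-yl]prop-2-enoate; 18 (5E)-6,10-dimethylundeca-1,5,9-trien-2-yl trifluoromethanesulfonate
Product: 19 methyl 2-[(2R,5S)-5-[(3R,7E)-3-hydroxy-8,12-dimethyl-4-methylidenetrideca-7,11-dien-1-yl]oxan-2-yl]prop-2-enoate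
Conditions: CrCl2 (10 mol%), Si-face-selective antipode of N-[2-(4-isopropyl-4,5-dihydro-1,3-oxazol-2-yl)-6-methoxyphenyl]methanesulfonamide (11 mol%), proton sponge (11 mol%), NiCl2·(2,9-dimethyl-1,10-phenanthroline) (2 mol%), Mn powder, Cp2ZrCl2, LiCl, MeCN, rt
Reagents that add atoms: none
Why: Zerovalent nickel, formed from the NiCl2 complex by Mn, should insert into the C–OTf bond of 18 and pass the alkenyl group to the chiral trivalent chromium–sulfonamide complex, which turns the former ketone carbon into a nucleophile that adds to the aldehyde carbon of 16; Cp2ZrCl2 takes the alkoxide off chromium and Mn returns chromium to the divalent state. The closest known reaction type is the catalytic asymmetric Nozaki–Hiyama–Kishi coupling of 2-halo- or 2-sulfonyloxy-1-alkenes with unbranched aliphatic aldehydes. No ring is closed; the step joins the two halves and forms the allylic alcohol with its 1,1-disubstituted alkene already in place, the alkene position being fixed by where the triflate sits. The new carbinol center should be set as (R) by the ligand on chromium (catalyst control), since the nearest substrate stereocenter is three atoms away and gives no bias. The step needs chemoselectivity for the aldehyde over the acrylate ester, and this is secured by the low basicity and aldehyde preference of alkenylchromium reagents, which do not add to esters or enoates, and by the low nickel loading, which disfavours Heck-type capture of the acrylate.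

Step 10
Reactants: 19 methyl 2-[(2R,5S)-5-[(3R,7E)-3-hydroxy-8,12-dimethyl-4-methylidenetrideca-7,11-dien-1-yl]oxan-2-yl]prop-2-enoate
Product: 20 2-[(2R,5S)-5-[(3R,7E)-3-hydroxy-8,12-dimethyl-4-methylidenetrideca-7,11-dien-1-yl]oxan-2-yl]prop-2-enoic acid (CNP0197923.2)
Conditions: LiOH·H2O, THF/MeOH/H2O, 0 °C → rt; then 0.5 M HCl to pH 4, 0 °C
Reagents that add atoms: lithium hydroxide [Li+].[OH-]
Why: Saponification of the methyl ester (acyl-oxygen cleavage by hydroxide) should give the acid, with the allylic alcohol, the alkenes and the three stereocenters inert to these conditions and to the brief, cold, mildly acidic work-up.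

**Compound list**

1 | (R)-4-benzyloxazolidin-2-one | O=C1N[C@H](Cc2ccccc2)CO1 | starting material
2 | hex-5-enoyl chloride | C=CCCCC(=O)Cl | starting material
3 | (R)-4-benzyl-3-(hex-5-enoyl)oxazolidin-2-one | C=CCCCC(=O)N1[C@H](Cc2ccccc2)COC1=O | intermediate
4 | tert-butyl acrylate | C=CC(=O)OC(C)(C)C | starting material
5 | tert-butyl (4S)-4-{[(4R)-4-benzyl-2-oxo-1,3-oxazolidin-3-yl]carbonyl}oct-7-enoate | C=CCC[C@H](C(=O)N1[C@H](Cc2ccccc2)COC1=O)CCC(=O)OC(C)(C)C | intermediate
6 | tert-butyl (4S)-4-(hydroxymethyl)oct-7-enoate | C=CCC[C@H](CO)CCC(=O)OC(C)(C)C | intermediate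
7 | (5S)-5-(but-3-en-1-yl)oxan-2-one | C=CCC[C@H]1CCC(=O)OC1 | intermediate
8 | methyl acetate | CC(=O)OC | starting material
9 | methyl 2-[(5S)-5-(but-3-en-1-yl)-2-hydroxyoxan-2-yl]acetate (anomer mixture) | C=CCC[C@H]1CCC(O)(CC(=O)OC)OC1 | intermediate
10 | methyl 2-[(2R,5S)-5-(but-3-en-1-yl)oxan-2-yl]acetate | C=CCC[C@H]1CC[C@H](CC(=O)OC)OC1 | intermediate
11 | methyl 2-[(2R,5R)-5-(3-oxopropyl)oxan-2-yl]acetate | O=CCC[C@H]1CC[C@H](CC(=O)OC)OC1 | intermediate
12 | methyl 2-[(2R,5R)-5-(3,3-dimethoxypropyl)oxan-2-yl]acetate | COC(OC)CC[C@H]1CC[C@H](CC(=O)OC)OC1 | intermediate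
13 | methyl 3-(dimethylamino)-2-[(2R,5R)-5-(3,3-dimethoxypropyl)oxan-2-yl]propanoate (α-epimer mixture) | COC(OC)CC[C@H]1CC[C@H](C(CN(C)C)C(=O)OC)OC1 | intermediate
14 | {2-[(2R,5R)-5-(3,3-dimethoxypropyl)oxan-2-yl]-3-methoxy-3-oxopropyl}trimethylammonium iodide | COC(OC)CC[C@H]1CC[C@H](C(C[N+](C)(C)C)C(=O)OC)OC1.[I-] | intermediate
15 | methyl 2-[(2R,5R)-5-(3,3-dimethoxypropyl)oxan-2-yl]prop-2-enoate | COC(OC)CC[C@H]1CC[C@H](C(=C)C(=O)OC)OC1 | intermediate
16 | methyl 2-[(2R,5R)-5-(3-oxopropyl)oxan-2-yl]prop-2-enoate | O=CCC[C@H]1CC[C@H](C(=C)C(=O)OC)OC1 | intermediate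
17 | (E)-geranylacetone, (5E)-6,10-dimethylundeca-5,9-dien-2-one | CC(=O)CC/C=C(\C)CCC=C(C)C | starting material
18 | (5E)-6,10-dimethylundeca-1,5,9-trien-2-yl trifluoromethanesulfonate | C=C(OS(=O)(=O)C(F)(F)F)CC/C=C(\C)CCC=C(C)C | intermediate
19 | methyl 2-[(2R,5S)-5-[(3R,7E)-3-hydroxy-8,12-dimethyl-4-methylidenetrideca-7,11-dien-1-yl]oxan-2-yl]prop-2-enoate | C=C(CC/C=C(\C)CCC=C(C)C)[C@H](O)CC[C@H]1CC[C@H](C(=C)C(=O)OC)OC1 | intermediate
20 | 2-[(2R,5S)-5-[(3R,7E)-3-hydroxy-8,12-dimethyl-4-methylidenetrideca-7,11-dien-1-yl]oxan-2-yl]prop-2-enoic acid | C=C(CC/C=C(\C)CCC=C(C)C)[C@H](O)CC[C@H]1CC[C@H](C(=C)C(=O)O)OC1 | target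

**Count and risks**

Total step count: 10. Longest linear sequence: 9 steps (steps 1–7, 9, 10); step 8 is the one-step side branch.

Steps most likely to fail:

1. Step 9. The risk is poor facial selectivity in the catalyst-controlled addition to an unbranched aldehyde. The fallback sets out from 16 and 18 and comes back at 19. The coupling would be run without the chiral ligand (CrCl2 in excess, NiCl2 1 mol%, DMF/THF, rt), which should give 19 together with its carbinol epimer methyl 2-[(2R,5S)-5-[(3S,7E)-3-hydroxy-8,12-dimethyl-4-methylidenetrideca-7,11-dien-1-yl]oxan-2-yl]prop-2-enoate F1. The mixture would be oxidised with Dess–Martin periodinane (NaHCO3, CH2Cl2) to the cross-conjugated enone methyl 2-[(2R,5R)-5-[(7E)-8,12-dimethyl-4-methylidene-3-oxotrideca-7,11-dien-1-yl]oxan-2-yl]prop-2-enoate F2. A Corey–Bakshi–Shibata reduction of F2 with (S)-1-methyl-3,3-diphenyltetrahydro-1H,3H-pyrrolo[1,2-c][1,3,2]oxazaborole and catecholborane (toluene, −78 °C), in which the branched alkenyl group acts as the large substituent, should then return 19 with the (R)-carbinol set by the reagent.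

2. Step 6. The risk is β-elimination of the ring oxygen from the ester enolate competing with the Mannich capture. The fallback sets out from lactone 7 and comes back at 15 without any ester enolate. Lithium (trimethylsilyl)acetylide (THF, −78 °C) should add to 7 to give the alkynyl hemiketal (5S)-5-(but-3-en-1-yl)-2-[(trimethylsilyl)ethynyl]oxan-2-ol F3. Et3SiH/BF3·OEt2 (CH2Cl2/MeCN, −40 °C) should reduce it with axial hydride delivery to the 2,5-trans oxane {[(2R,5S)-5-(but-3-en-1-yl)oxan-2-yl]ethynyl}trimethylsilane F4. Ozonolysis of the butenyl group (the silylalkyne reacts far more slowly) should give 3-{(3R,6R)-6-[(trimethylsilyl)ethynyl]oxan-3-yl}propanal F5, and acetalisation as in step 5 should give {[(2R,5R)-5-(3,3-dimethoxypropyl)oxan-2-yl]ethynyl}trimethylsilane F6. K2CO3/MeOH should remove silicon to give (2R,5R)-5-(3,3-dimethoxypropyl)-2-ethynyloxane F7. Markovnikov methoxycarbonylation of the terminal alkyne (Pd(OAc)2, 2-(diphenylphosphino)pyridine, CH3SO3H, CO, MeOH) should then build the 2-substituted acrylate directly and deliver 15.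

3. Step 8. The risk is loss of regiocontrol in the enolisation (deprotonation at C3 instead of the methyl group), giving internal enol triflates that are hard to remove. The fallback sets out from 17 and comes back at 19. Condensation with 2,4,6-triisopropylbenzenesulfonohydrazide should give N'-[(5E)-6,10-dimethylundeca-5,9-dien-2-ylidene]-2,4,6-triisopropylbenzenesulfonohydrazide F8. A Shapiro reaction (n-BuLi, 2.2 equiv, THF, −78 → 0 °C), which deprotonates the methyl side, and an iodine quench of the 2-lithio-1-alkene should give (5E)-2-iodo-6,10-dimethylundeca-1,5,9-triene F9 as a single regioisomer. F9 would take the place of 18 in the coupling of step 9 with 16.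

**Further compounds**

F1 | step 9 | methyl 2-[(2R,5S)-5-[(3S,7E)-3-hydroxy-8,12-dimethyl-4-methylidenetrideca-7,11-dien-1-yl]oxan-2-yl]prop-2-enoate | C=C(CC/C=C(\C)CCC=C(C)C)[C@@H](O)CC[C@H]1CC[C@H](C(=C)C(=O)OC)OC1
F2 | step 9 | methyl 2-[(2R,5R)-5-[(7E)-8,12-dimethyl-4-methylidene-3-oxotrideca-7,11-dien-1-yl]oxan-2-yl]prop-2-enoate | C=C(CC/C=C(\C)CCC=C(C)C)C(=O)CC[C@H]1CC[C@H](C(=C)C(=O)OC)OC1
F3 | step 6 | (5S)-5-(but-3-en-1-yl)-2-[(trimethylsilyl)ethynyl]oxan-2-ol | C=CCC[C@H]1CCC(O)(C#C[Si](C)(C)C)OC1
F4 | step 6 | {[(2R,5S)-5-(but-3-en-1-yl)oxan-2-yl]ethynyl}trimethylsilane | C=CCC[C@H]1CC[C@H](C#C[Si](C)(C)C)OC1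
F5 | step 6 | 3-{(3R,6R)-6-[(trimethylsilyl)ethynyl]oxan-3-yl}propanal | O=CCC[C@H]1CC[C@H](C#C[Si](C)(C)C)OC1
F6 | step 6 | {[(2R,5R)-5-(3,3-dimethoxypropyl)oxan-2-yl]ethynyl}trimethylsilane | COC(OC)CC[C@H]1CC[C@H](C#C[Si](C)(C)C)OC1
F7 | step 6 | (2R,5R)-5-(3,3-dimethoxypropyl)-2-ethynyloxane | COC(OC)CC[C@H]1CC[C@H](C#C)OC1
F8 | step 8 | N'-[(5E)-6,10-dimethylundeca-5,9-dien-2-ylidene]-2,4,6-triisopropylbenzenesulfonohydrazide | CC(CC/C=C(\C)CCC=C(C)C)=NNS(=O)(=O)c1c(C(C)C)cc(C(C)C)cc1C(C)C
F9 | step 8 | (5E)-2-iodo-6,10-dimethylundeca-1,5,9-triene | C=C(I)CC/C=C(\C)CCC=C(C)C
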